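## The problem

3,4,6-Tribromoindole (12) is a flat, achiral bicycle in which a benzene ring and a pyrrole ring share the C3a–C7a bond, so the difficulty is regiochemical, not stereochemical. The C3 bromine is the easy one, because C3 is the innately nucleophilic carbon of an indole. The bromines at C4 and C6 stand meta to each other at positions that electrophilic substitution of an indole does not reach cleanly, so they must come in with the six-membered ring or be fixed by the ring-forming step. A stereocentre that appears on the way (C2 of an indoline) is transient and needs no control. Three C–Br bonds restrict the reagents: alkyllithiums, low-valent palladium or nickel, hydrogenation and tin hydrides are tolerable only where a bromine is meant to be spent. The free 3-bromoindole is the most fragile array (acid, light, further halogenation), and its C3 bromine is crowded by the peri bromine at C4, so this bromine should be introduced last. The enabling feature is that N1 and C3 sit on the adjacent benzenoid carbons C7a and C3a, with the C4 bromine directly beside C3a. An aryne spanning C3a–C7a is therefore polarised so that nitrogen goes to C7a and the carbanion appears at C3a, where the C3–C3a bond must form.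

## Retrosynthesis

**C3–Br.** The C3–Br bond of 12 is cut first, giving 4,6-dibromoindole (11). Carrying this bromine through earlier steps would expose a labile 3-bromoindole to base, oxidant and fluoride, and would place a second leaving group near the anionic centre of the ring-forming step. The precursor has one bromine less and is a stable indole. The forward reaction needs clean monobromination at C3 without attack at C2.

**N-carbamate and C2 carboxyl.** 11 is traced to its N-Boc derivative 10, and 10 to the indoline acid 9 by putting a carboxyl group back on C2 and hydrogens on C2 and C3. In the forward sense the C2–CO2H bond and one C3–H bond are broken in a single oxidative decarboxylation, so the carboxyl serves as the leaving group of the aromatisation. The neighbouring option is N-deprotection, dehydrogenation, hydrolysis and protodecarboxylation of an indole-2-carboxylic acid. It is longer and ends with a hot metal-mediated step on a tribromide-to-be. 9 comes from the methyl ester 8 by hydrolysis. The carboxyl is the price of the next disconnection, because it makes the two-carbon partner a Michael acceptor.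

**N1–C7a and C3–C3a (key disconnection).** Both bonds of 8 to the benzene ring are cut together, giving 3,5-dibromobenzyne (7) and methyl 2-[(tert-butoxycarbonyl)amino]acrylate (6). Single-bond cuts of the five-membered ring would start from a dibromoaniline and form the two bonds in separate operations. This cut takes both off the arene at once and lets a bromine that belongs to the target dictate the regiochemistry. The aryne is released from the silyl triflate 5. The forward step asks that nitrogen add to C7a only and that the ortho-bromoaryl anion close the ring before it is protonated or loses bromide.

**C–Si and O–Tf.** 5 is cut at the O–S bond and the C–Si bond. Both come from trimethyl(2,4,6-tribromophenoxy)silane (2) by bromine–lithium exchange at an ortho bromine (aryllithium 3), silyl migration from oxygen to carbon (phenolate 4) and triflation. 2 is the silyl ether of 2,4,6-tribromophenol (1). In 1 the two ortho bromines are equivalent, so either may be exchanged. The phenol carbon becomes C3a, the exchanged carbon C7a, and the remaining ortho and para bromines become the C4 and C6 bromines. The forward step needs exchange ortho and not para to oxygen. 1 and 6 are purchased.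

## Roads not taken

**Alternative 1:** The cut removes C3a–C7a, C4–C5 and C6–C7, so the benzene ring is assembled from three alkynes and the nitrogen ring from a tether. RhCl(PPh3)3 would cyclotrimerise the ynamide diyne N-ethynyl-4-methyl-N-[4-(trimethylsilyl)but-3-yn-1-yl]benzenesulfonamide (A2) with ethynyltrimethylsilane (A3) to give 1-tosyl-4,6-bis(trimethylsilyl)indoline (A1).
- Merits: both rings form in one step from acyclic material, silicon marks C4 and C6 for later ipso-bromination, and no aryl anion ever sits beside a leaving group.
- Weak points: the meta (4,6) versus ortho (4,5) placement of the second silyl group depends only on steric bias in the insertion of A3. A2 needs several steps, including an N-alkynylation. After A1 there remain two bromodesilylations, dehydrogenation, C3 bromination and detosylation, and the N-sulfonyl indoline ring can brominate para to nitrogen during the ipso steps.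
- Comparison: this road avoids the fragile ortho-bromoaryl anion and the lead oxidant, and it would be the more adaptable one for analogues. The chosen plan sets against this a purchased benzene ring that already carries both benzenoid bromines, and a sequence shorter by several steps.

**Alternative 2:** The cut is C5–C6, building the benzene ring onto a pyrrole. On heating with a hindered base, 3-(1-bromovinyl)-2-(2,2-dibromovinyl)-1-(phenylsulfonyl)pyrrole (A5) would undergo six-electron electrocyclisation through the pyrrole C2–C3 bond. Loss of HBr across C5–C6 would then give 4,6-dibromo-1-(phenylsulfonyl)indole (A4).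
- Merits: the vinyl bromides fix the 4,6-pattern without ambiguity, aromatisation needs no oxidant, and no carboxyl group has to be removed.
- Weak points: the closure must break pyrrole aromaticity and push one bromine of the dibromovinyl terminus inward, so it needs high temperature. Under base and heat the dibromoalkene and the 1-bromoalkene are prone to elimination to alkynes. A5 itself requires a 2,3-difunctionalised pyrrole and two different bromo-olefinations, and A4 still needs desulfonylation and C3 bromination.
- Comparison: if A5 were at hand this road would be comparable in length after the key step. The chosen plan sets against it bought starting materials and a ring closure that runs at room temperature.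

**Alternative 3:** The cut is the indole N1–C2 bond, reached by deleting one carbon from a quinoline. Irradiation near 390 nm would convert 4,5,7-tribromo-2-methylquinoline 1-oxide (A7) into 5,6,8-tribromo-2-methyl-3,1-benzoxazepine (A8). Acid in the same pot would contract A8 to 1-acetyl-3,4,6-tribromoindole (A6), the old quinoline C2 leaving the ring as the acetyl carbon.
- Merits: all three bromines are in place before the key step, and A6 needs only deacetylation. A7 is about three conventional operations from an aniline, so the whole sequence could be near five steps, shorter than the seven planned here.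
- Weak points: three heavy atoms on the chromophore favour intersystem crossing, and the triplet N-oxide deoxygenates instead of rearranging. The 4-bromine of A7 is activated toward substitution and strained against the peri 5-bromine. The electron-poor bromo enol ether of A8 should resist the protonation that starts the contraction.
- Comparison: this road is better in step count and in having no regiochemical question. The chosen plan sets against this a ground-state polar ring formation of a well-documented class, a commodity phenol as the arene, and a C3 bromine that appears only in the last step.

Key step: step 3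

Remark on the chemistry: 8 and 9 are racemic at C2, and step 5 removes this centre, so no stereocontrol is sought in step 3. Compounds 1 and 6 are taken as purchased.

## Route

Step 1
Reactants: 1 2,4,6-tribromophenol
Product: 2 trimethyl(2,4,6-tribromophenoxy)silane
Conditions: HMDS (0.7 equiv), THF, 70 °C; evaporate, use crude
Reagents that add atoms: hexamethyldisilazane, C[Si](C)(C)N[Si](C)(C)C
Why: O-silylation of an acidic phenol by a silazane with loss of ammonia, which needs no added base and leaves no salt; the moisture-sensitive aryl silyl ether is carried on without purification.

Step 2
Reactants: 2 trimethyl(2,4,6-tribromophenoxy)silane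
Product: 5 2,4-dibromo-6-(trimethylsilyl)phenyl trifluoromethanesulfonate, via aryllithium 3 (not isolated), via lithium phenolate 4 (not isolated)
Conditions: n-BuLi (1.0 equiv), THF, −78 °C; then Tf2O (1.1 equiv), −78 → 0 °C
Reagents that add atoms: trifluoromethanesulfonic anhydride, O=S(=O)(OS(=O)(=O)C(F)(F)F)C(F)(F)F
Why: Bromine–lithium exchange ortho to the silyloxy group gives 3, which undergoes a fast 1,3 oxygen-to-carbon silyl shift (retro-Brook rearrangement) to 4, and the phenolate is then triflated. Exchange at the para bromine is reversible and has no such outlet, so the ortho pathway should drain the mixture; one equivalent of n-BuLi protects the remaining bromines.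

Step 3
Reactants: 5 2,4-dibromo-6-(trimethylsilyl)phenyl trifluoromethanesulfonate; 6 methyl 2-[(tert-butoxycarbonyl)amino]acrylate
Product: 8 1-tert-butyl 2-methyl 4,6-dibromoindoline-1,2-dicarboxylate (racemic at C2), via 3,5-dibromobenzyne 7 (not isolated)
Conditions: Bu4N[Ph3SiF2] (TBAT, 2 equiv), 6 (1.5 equiv), THF, 23 °C, slow addition of 5
Reagents that add atoms: none
Why: Fluoride attacks silicon in 5 and triflate leaves, so aryne 7 is released slowly into an excess of 6. The carbamate nitrogen adds to the aryne carbon remote from the flanking bromine (future C7a), because that bromine distorts the aryne so that the distal carbon is the electrophilic one and the carbanion develops at the future C3a beside C–Br. The aryl anion then adds to the CH2 terminus of the acrylate (C3–C3a), a formally 5-endo-trig closure of the five-membered ring onto a Michael acceptor, and the ester enolate takes up the proton that came from N–H. The closest known reaction type is the fluoride-induced aryne annulation of N-carbamoyl dehydroalanine esters to indoline-2-carboxylates, together with distal addition of nucleophiles to 3-haloarynes. The one new stereocentre, C2, is set by unselective protonation of the enolate, so 8 is racemic and the centre is erased in step 5. The selectivity needed is regiochemical (nitrogen at C7a, not C3a); the bromine next to the triple bond secures it, and the second bromine, para to the carbanion, exerts only a weak opposing pull. The tert-butyl carbamate is kept because its carbonyl is too poor an electrophile to intercept the aryl anion, which would divert an N-acyl analogue toward an isoquinoline.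

Step 4
Reactants: 8 1-tert-butyl 2-methyl 4,6-dibromoindoline-1,2-dicarboxylate
Product: 9 1-(tert-butoxycarbonyl)-4,6-dibromoindoline-2-carboxylic acid (racemic)
Conditions: LiOH·H2O, THF/MeOH/H2O, 0 → 23 °C; then 1 M HCl to pH 3, 0 °C
Reagents that add atoms: lithium hydroxide, [Li+].[OH-]
Why: Saponification of a methyl ester; the tert-butyl carbamate and the aryl bromides are inert to aqueous hydroxide at room temperature, and epimerisation at C2 is irrelevant.

Step 5
Reactants: 9 1-(tert-butoxycarbonyl)-4,6-dibromoindoline-2-carboxylic acid
Product: 10 tert-butyl 4,6-dibromoindole-1-carboxylate
Conditions: Pb(OAc)4 (1.2 equiv), Cu(OAc)2 (0.1 equiv), pyridine, PhH, 80 °C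
Reagents that add atoms: none
Why: Kochi-type oxidative decarboxylation of an N-acyl α-amino acid: the carboxylate on tetravalent lead fragments to CO2 and the C2 radical, which is oxidised (assisted by divalent copper) to the N-acyliminium ion, and loss of the benzylic C3 proton gives the aromatic N-Boc indole. The C2 stereocentre disappears here; aryl bromides are inert to these oxidants and pyridine buffers the acetic acid so the carbamate stays on.

Step 6
Reactants: 10 tert-butyl 4,6-dibromoindole-1-carboxylate
Product: 11 4,6-dibromoindole
Conditions: K2CO3 (0.3 equiv), MeOH, 40 °C
Reagents that add atoms: none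
Why: Methanolysis of an indole N-carbamate by acyl transfer to methoxide; the dibromoindolide is a good leaving group, and the absence of acid avoids tert-butylation or oligomerisation of the free indole.

Step 7
Reactants: 11 4,6-dibromoindole
Product: 12 3,4,6-tribromoindole
Conditions: NBS (1.0 equiv), DMF, −20 → 0 °C, dark
Reagents that add atoms: N-bromosuccinimide, O=C1CCC(=O)N1Br
Why: Electrophilic aromatic substitution of an N–H indole at C3, its enamine-like and most nucleophilic carbon; the benzenoid ring is deactivated by two bromines, and one equivalent at low temperature should stop at monobromination before C2 is attacked.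

## Compound list

1 | 2,4,6-tribromophenol | Oc1c(Br)cc(Br)cc1Br | starting material
2 | trimethyl(2,4,6-tribromophenoxy)silane | C[Si](C)(C)Oc1c(Br)cc(Br)cc1Br | intermediate
3 | [3,5-dibromo-2-(trimethylsilyloxy)phenyl]lithium (formed and consumed in step 2) | [Li]c1cc(Br)cc(Br)c1O[Si](C)(C)C | intermediate
4 | lithium 2,4-dibromo-6-(trimethylsilyl)phenolate (formed and consumed in step 2) | [Li+].[O-]c1c(Br)cc(Br)cc1[Si](C)(C)C | intermediate
5 | 2,4-dibromo-6-(trimethylsilyl)phenyl trifluoromethanesulfonate | C[Si](C)(C)c1cc(Br)cc(Br)c1OS(=O)(=O)C(F)(F)F | intermediate
6 | methyl 2-[(tert-butoxycarbonyl)amino]acrylate | C=C(NC(=O)OC(C)(C)C)C(=O)OC | starting material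
7 | 3,5-dibromobenzyne (formed and consumed in step 3) | BrC1=CC(Br)=CC#C1 | intermediate
8 | 1-tert-butyl 2-methyl 4,6-dibromoindoline-1,2-dicarboxylate (racemic) | COC(=O)C1Cc2c(Br)cc(Br)cc2N1C(=O)OC(C)(C)C | intermediate
9 | 1-(tert-butoxycarbonyl)-4,6-dibromoindoline-2-carboxylic acid (racemic) | OC(=O)C1Cc2c(Br)cc(Br)cc2N1C(=O)OC(C)(C)C | intermediate
10 | tert-butyl 4,6-dibromoindole-1-carboxylate | CC(C)(C)OC(=O)n1ccc2c(Br)cc(Br)cc21 | intermediate
11 | 4,6-dibromoindole | Brc1cc(Br)c2cc[nH]c2c1 | intermediate
12 | 3,4,6-tribromoindole | Brc1cc(Br)c2c(Br)c[nH]c2c1 | target

## Step count and risks

Total steps: 7. Longest linear sequence: 7 steps (1 → 12); 6 is purchased and enters at step 3.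

**Step 3 (key step).** The ortho-bromoaryl anion may be protonated, or may lose bromide to form a second aryne, before the 5-endo closure occurs. Nitrogen addition at the wrong aryne carbon is a smaller risk.
Fallback, from 5 to 11: the two bonds are made one after the other by an aryne Fischer indole sequence.
- Methyl 2-[2-(4-methylphenylsulfonyl)hydrazinylidene]propanoate F1 is prepared from methyl pyruvate and tosylhydrazide.
- F1 would be N-arylated by the aryne released from 5 with CsF in MeCN. Here protonation of the aryl anion is the wanted outcome, giving methyl 2-[2-(3,5-dibromophenyl)-2-(4-methylphenylsulfonyl)hydrazinylidene]propanoate F2.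
- BF3·OEt2 in hot MeCN should induce the [3,3] shift and loss of ammonia. The 3,5-dibromophenyl ring is symmetrical, so either ortho carbon leads to methyl 4,6-dibromo-1-(4-methylphenylsulfonyl)indole-2-carboxylate F3.
- KOH in aqueous methanol at reflux should cleave ester and sulfonamide to 4,6-dibromoindole-2-carboxylic acid F4.
- Silver-catalysed protodecarboxylation (Ag2CO3, AcOH, DMSO, 120 °C) rejoins the route at 11.

**Step 5.** The N-acyliminium ion may be captured by acetate instead of losing the C3 proton, or the carbamate may be lost to acid, after which the unprotected ring would be oxidised.
Fallback, from 9 to 11: decarboxylation is made reductive and the aromatisation is done separately.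
- 9 is converted with N-hydroxypyridine-2-thione, DCC and DMAP (CH2Cl2, dark) into the Barton ester 1-tert-butyl 2-(2-thioxopyridin-1(2H)-yl) 4,6-dibromoindoline-1,2-dicarboxylate F5.
- Visible light with t-BuSH should give tert-butyl 4,6-dibromoindoline-1-carboxylate F6 by a thiol-mediated radical chain that leaves aryl bromides alone.
- TFA in CH2Cl2 gives 4,6-dibromoindoline F7.
- Dehydrogenation with MnO2 in CH2Cl2 returns to the route at 11.

**Step 2.** Exchange may occur at the para bromine or at two bromines, or silyl migration may be incomplete before triflation.
Fallback, from 1 to 5: the site is fixed by chelation and silicon is delivered from outside.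
- 1 is protected with MOMCl and i-Pr2NEt as 1,3,5-tribromo-2-(methoxymethoxy)benzene F8.
- i-PrMgCl·LiCl (THF, −20 °C) should exchange the bromine ortho to the chelating acetal, and Me3SiCl then gives [3,5-dibromo-2-(methoxymethoxy)phenyl]trimethylsilane F9.
- HCl in MeOH frees 2,4-dibromo-6-(trimethylsilyl)phenol F10.
- Tf2O and pyridine give 5.

**Step 7.** A second bromination at C2, oxidative decomposition of the free indole, or slow attack at the crowded C3 may spoil the last step.
Fallback, from 10 to 12: the order of the last two steps is reversed.
- 10 is brominated with NBS in DMF at 23 °C to tert-butyl 3,4,6-tribromoindole-1-carboxylate F11. The carbamate tempers the ring against over-bromination.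
- K2CO3 in MeOH then releases 12 in a final, non-oxidising step.

## Further compounds

F1 | step 3 | methyl 2-[2-(4-methylphenylsulfonyl)hydrazinylidene]propanoate | COC(=O)C(C)=NNS(=O)(=O)c1ccc(C)cc1
F2 | step 3 | methyl 2-[2-(3,5-dibromophenyl)-2-(4-methylphenylsulfonyl)hydrazinylidene]propanoate | COC(=O)C(C)=NN(c1cc(Br)cc(Br)c1)S(=O)(=O)c1ccc(C)cc1
F3 | step 3 | methyl 4,6-dibromo-1-(4-methylphenylsulfonyl)indole-2-carboxylate | COC(=O)c1cc2c(Br)cc(Br)cc2n1S(=O)(=O)c1ccc(C)cc1
F4 | step 3 | 4,6-dibromoindole-2-carboxylic acid | OC(=O)c1cc2c(Br)cc(Br)cc2[nH]1
F5 | step 5 | 1-tert-butyl 2-(2-thioxopyridin-1(2H)-yl) 4,6-dibromoindoline-1,2-dicarboxylate (racemic) | CC(C)(C)OC(=O)N1C(C(=O)On2ccccc2=S)Cc2c(Br)cc(Br)cc21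
F6 | step 5 | tert-butyl 4,6-dibromoindoline-1-carboxylate | CC(C)(C)OC(=O)N1CCc2c(Br)cc(Br)cc21
F7 | step 5 | 4,6-dibromoindoline | Brc1cc(Br)c2CCNc2c1
F8 | step 2 | 1,3,5-tribromo-2-(methoxymethoxy)benzene | COCOc1c(Br)cc(Br)cc1Br
F9 | step 2 | [3,5-dibromo-2-(methoxymethoxy)phenyl]trimethylsilane | COCOc1c(Br)cc(Br)cc1[Si](C)(C)C
F10 | step 2 | 2,4-dibromo-6-(trimethylsilyl)phenol | Oc1c(Br)cc(Br)cc1[Si](C)(C)C
F11 | step 7 | tert-butyl 3,4,6-tribromoindole-1-carboxylate | CC(C)(C)OC(=O)n1cc(Br)c2c(Br)cc(Br)cc21
A1 | alternative 1 | 1-tosyl-4,6-bis(trimethylsilyl)indoline | C[Si](C)(C)c1cc([Si](C)(C)C)c2CCN(S(=O)(=O)c3ccc(C)cc3)c2c1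
A2 | alternative 1 | N-ethynyl-4-methyl-N-[4-(trimethylsilyl)but-3-yn-1-yl]benzenesulfonamide | C#CN(CCC#C[Si](C)(C)C)S(=O)(=O)c1ccc(C)cc1
A3 | alternative 1 | ethynyltrimethylsilane | C#C[Si](C)(C)C
A4 | alternative 2 | 4,6-dibromo-1-(phenylsulfonyl)indole | Brc1cc(Br)c2ccn(S(=O)(=O)c3ccccc3)c2c1
A5 | alternative 2 | 3-(1-bromovinyl)-2-(2,2-dibromovinyl)-1-(phenylsulfonyl)pyrrole | C=C(Br)c1ccn(S(=O)(=O)c2ccccc2)c1C=C(Br)Br
A6 | alternative 3 | 1-acetyl-3,4,6-tribromoindole | CC(=O)n1cc(Br)c2c(Br)cc(Br)cc21
A7 | alternative 3 | 4,5,7-tribromo-2-methylquinoline 1-oxide | Cc1cc(Br)c2c(Br)cc(Br)cc2[n+]1[O-]
A8 | alternative 3 | 5,6,8-tribromo-2-methyl-3,1-benzoxazepine | CC1=Nc2cc(Br)cc(Br)c2C(Br)=CO1
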